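Which recipe ends with the most product after 12 h: a cold flask that has to use its hours, or a hot one that stops early?

| setting | north-west | west | south | autumn | summer | dawn | noon |
|---|---|---|---|---|---|---|---|
| substrate | 0.34 M | 0.75 M | 0.50 M | 0.50 M | 0.50 M | 0.50 M | 0.50 M |
| coupling partner | 0.40 M | 0.40 M | 0.60 M | 0.400 M | 0.400 M | 0.400 M | 0.400 M |
| temperature | 112 °C | 140 °C | 112 °C | 100 °C |  | 125 °C | 150 °C |
| remark | run made earlier | run made earlier | run made earlier |  | at 100 °C until 4.0 h, from then on at 150 °C |  |  |
| time |  |  |  | 12 h | 12 h | 12 h | 12 h |

- north-west (time / h: product / %): 0.500: 21; 1.50: 44; 3.00: 58; 4.00: 65; 6.00: 68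
- west (time / min: product / %): 8.00: 38; 15.0: 45; 25.0: 45; 50.0: 44; 90.0: 44
- south (time / h: product / %): 1.33: 55; 3.00: 67; 4.00: 75; 6.00: 80

(scatter of a reading: 2 percentage points)

- the best flask by amount of product, in percent of the substrate charged; "all alike" if 1.5 percentage points covers them all (autumn / summer / dawn / noon / all alike)
- amount of product at the end, in percent of the substrate charged, autumn
- amount of product at the end, in percent of the substrate charged, summer
- amount of product at the end, in percent of the substrate charged, dawn
- amount of product at the end, in percent of the substrate charged, noon

Each of the four flasks asked about carries 0.800 equivalents of coupling partner to substrate, so in them the coupling partner is the limiting reagent, and the yield depends on how much of it reaches product. The west run shows that not all of it does. It stands flat from 15.0 min to 90.0 min with 0.413 M of substrate unused. We read that as a partner lost by a second path, and so we need two amounts: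

product made = 0.338 M

partner lost = 0.40 M − 0.338 M = 0.0625 M

Their ratio, product made per partner lost, we call the split: 5.40, a reading from the west run with its scatter.

A flask that uses up its partner ends at

yield = (partner charge / substrate charge) × split / (split + one)

Taking the split in proportion to substrate, the west split falls to 3.60 at our charge, which gives 62.6 % at 140 °C. We expect noon, hotter still, to end below that. The south run was still rising at its last reading, so it gives no split at 112 °C. We bet on autumn, which has twice the 6.00 h of that run, though at 100 °C and not 112 °C.

The forecast gave 54 % for autumn, 56 % for summer, 61 % for dawn and 50 % for noon, with dawn best, on the ground that “hot runs stall earlier”.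

The flasks give 71.2 % for autumn, 65.3 % for summer, 61.3 % for dawn and 46.6 % for noon, so autumn is best.

    substrate + coupling partner → product, rate k1*[substrate]^2*[coupling partner]^0.5 (k = 0.0280 /M^1.5/min, Ea = 61.0 kJ/mol)
    coupling partner → decomposed reagent (k = 6.80 × 10⁻⁴ /min, Ea = 124 kJ/mol)
    (constants at 100 °C)

Noon holds 0 % of its partner at the end, with 0.167 M of decomposed reagent, so its split is 1.40. The west split, a reading at 140 °C, scaled now by the square of substrate as in the rate equation and not in proportion, gives 2.40, and noon, at 150 °C, stands lower. Now take a neighbour of noon charged with 0.20 M of substrate. With the partner charge held, the same square turns the noon split into 0.223, which gives 36.5 %. The neighbour, with 0 % of its partner left, gives 40.9 %.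

The numbers in the tables come from a simulation on assumed constants; scatter was added.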